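**Assumptions:** The target has no stereocentres. The only stereo-element is the E-enone, so "single enantiomer" does not apply. The route is 2 steps. Compound 1 is taken as commercially available, and it is also made in one step by selective 4-O-methylation of phloroacetophenone.

## Retrosynthesis
1. Target, an E-2'-hydroxychalcone, ⇒ Claisen–Schmidt aldol between aryl methyl ketone **4** and 4-hydroxybenzaldehyde (**3**). The E-alkene is set by dehydration.
2. Ketone **4** ⇒ ortho-C-prenylation of 2',6'-dihydroxy-4'-methoxyacetophenone (**1**) with prenyl bromide (**2**). The 3'- and 5'-positions of **1** are equivalent by symmetry, so only one regioisomer is possible.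
3. No ring is constructed. The aromatic ring is purchased already carrying the OH, OMe and acetyl groups.

## Forward route

**Step 1**
Reactants: **1**, 2',6'-dihydroxy-4'-methoxyacetophenone; **2**, prenyl bromide (1-bromo-3-methylbut-2-ene)
Product: **4**, 1-[2,6-dihydroxy-4-methoxy-3-(3-methylbut-2-en-1-yl)phenyl]ethan-1-one
Conditions: KOH (2.2 equiv), H2O/MeOH, 0 °C → rt, 12 h; then dilute HCl workup. Prenyl bromide is used at 1.0–1.1 equiv and added slowly.
Reagents that add atoms: prenyl bromide, CC(C)=CCBr
Why: The doubly chelated phenolate reacts at carbon through its ortho/para-activated ring position (Friedel–Crafts-type C-alkylation of a phenolate in water). Because the 3'- and 5'-positions are equivalent, one regioisomer forms, and limiting the bromide suppresses bis-prenylation. No stereocentre is formed.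

**Step 2**
Reactants: **4**; **3**, 4-hydroxybenzaldehyde
Product: **5**, xanthogalenol, (E)-1-[2,6-dihydroxy-4-methoxy-3-(3-methylbut-2-enyl)phenyl]-3-(4-hydroxyphenyl)prop-2-en-1-one
Conditions: 50% aq. KOH (about 8 equiv), EtOH, rt → 50 °C, 24–48 h, under N2. Cool, acidify to pH 3 with 2 M HCl, extract with EtOAc, and purify by silica chromatography.
Reagents that add atoms: none (the aldehyde is the reactant and water is lost)
Why: This is a Claisen–Schmidt (base-mediated aldol condensation). Excess base generates the polyphenolate, and the enolate of the acetyl group adds to the aldehyde. E1cB dehydration gives the conjugated enone, and the thermodynamically favoured E-isomer forms selectively (J ≈ 15.5 Hz). The prenyl alkene, aryl methyl ether and free phenols all survive, and the chelated 2'/6'-OH groups do not need protection.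

## Check against the target SMILES
- Ring substitution in **5**: C1' carries the enone, C2' and C6' carry OH, C3' carries prenyl, C4' carries OMe, and C5' is H. This matches COc1cc(O)c(C(=O)/C=C/Ar)c(O)c1CC=C(C)C.
- The B ring is 4-hydroxyphenyl and the alkene is E.
- Atom balance, step 1: C10H12O4 + C5H9Br → C15H20O4 + HBr.
- Atom balance, step 2: C15H20O4 + C7H6O2 → C22H24O5 + H2O.
- The only stereo-element, the E-alkene, is set in step 2 and not altered afterwards.

## Compound list
1 | 2',6'-dihydroxy-4'-methoxyacetophenone | COc1cc(O)c(C(C)=O)c(O)c1 | starting material
2 | prenyl bromide | CC(C)=CCBr | starting material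
3 | 4-hydroxybenzaldehyde | O=Cc1ccc(O)cc1 | starting material
4 | 1-[2,6-dihydroxy-4-methoxy-3-prenylphenyl]ethanone | COc1cc(O)c(C(C)=O)c(O)c1CC=C(C)C | intermediate
5 | xanthogalenol | COc1cc(O)c(C(=O)/C=C/c2ccc(O)cc2)c(O)c1CC=C(C)C | target

**Total steps:** 2. **Longest linear sequence:** 2.

## Three steps most likely to fail
1. **Step 1, C- versus O-prenylation and mono- versus di-prenylation.** Yields may be modest because of O-prenyl ether and 3,5-diprenyl by-products.
   Fallback: O-prenylate (prenyl bromide, K2CO3, acetone), then carry out a Lewis-acid-mediated Claisen-type ortho-migration. Alternatively, use a MOM-protected acetophenone and direct ortho-lithiation/prenylation, as in protected-acetophenone syntheses of xanthohumol.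
2. **Step 2, aldol with a deactivated phenolate aldehyde.** 4-Hydroxybenzaldehyde is a poor electrophile as its phenolate, so conversion may stall.
   Fallback: use 4-(methoxymethoxy)benzaldehyde with the bis-MOM-protected ketone. Do the aldol under standard conditions, then remove the MOM groups with HCl/MeOH at rt.
3. **Step 2 workup, isomerisation of the 2'-hydroxychalcone to the flavanone, or cyclisation with the prenyl group.** This is promoted by prolonged base or acid.
   Fallback: run the condensation under non-cyclising conditions and quench cold. If needed, build the enone by a different disconnection, for example a Heck or Suzuki coupling of 4-hydroxyphenylboronic acid with the aryl vinyl ketone, or a Wittig/HWE route from the aryl ketone.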